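**Plan**
1. Retrosynthesis: after removing the 7-O-acetyl group and the C3'=C4' double bond, ring B is cut at O1'–C8a' and O1'–C2' (Baeyer–Villiger retron, back to a 1-indanone). The indanone is cut at its aryl–C(=O) bond (Friedel–Crafts), ring A at C3=C4 and O1–C2 (Perkin condensation), and the aryloxyacetic acid at its ArO–CH2 bond.
2. Forward: an aryloxyacetic acid carrying a masked propanoic acid chain (from syringaldehyde) and 2,4-dihydroxy-3,5-dimethoxybenzaldehyde (from 2-methoxyresorcinol) are condensed to ring A. The five-membered ketone is then closed onto the symmetric ring and expanded with a peracid to the lactone of ring B, which is dehydrogenated before the acetate is removed.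
3. Enabling feature: O1' of ring B sits between C2' and C8a', and C8a' is ortho to the C8' methoxy and para to the C6' methoxy group. This is the electron-rich aryl carbon that migrates to oxygen when the corresponding 1-indanone meets a peracid.
4. Stereochemistry: the target has no stereocentre; the E alkene of the cinnamate and the carbinol carbon of the Criegee adduct are both erased again.

Key step: step 10

Remark: the target has no stereocentre and no configurationally stable axis, so it is achiral and "single enantiomer" reduces to the one constitution shown; primed locants denote the atoms of ring B (the 7-aryloxy coumarin).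

**Step 1**
Reactants: 1 syringaldehyde (4-hydroxy-3,5-dimethoxybenzaldehyde); 2 benzyl bromoacetate
Product: 3 benzyl 2-(4-formyl-2,6-dimethoxyphenoxy)acetate
Conditions: K2CO3, DMF, rt to 50 °C
Reagents that add atoms: none
Why: Williamson ether synthesis, in which the phenoxide is alkylated by the reactive α-bromo ester while carbonate is too weak a base to start aldol or Darzens chemistry at the aldehyde.

**Step 2**
Reactants: 3 benzyl 2-(4-formyl-2,6-dimethoxyphenoxy)acetate; 4 tert-butyl (triphenylphosphoranylidene)acetate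
Product: 5 tert-butyl (E)-3-[4-(2-benzyloxy-2-oxoethoxy)-3,5-dimethoxyphenyl]prop-2-enoate
Conditions: CH2Cl2, rt to 40 °C
Reagents that add atoms: none
Why: Wittig olefination with a stabilised ylide, which should attack only the aldehyde and give the E cinnamate (the geometry is irrelevant, since the alkene is reduced next).

**Step 3**
Reactants: 5 tert-butyl (E)-3-[4-(2-benzyloxy-2-oxoethoxy)-3,5-dimethoxyphenyl]prop-2-enoate
Product: 7 2-[4-(3-tert-butoxy-3-oxopropyl)-2,6-dimethoxyphenoxy]acetic acid, via saturated benzyl ester 6 (not isolated)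
Conditions: H2 (1 atm), 10% Pd/C, EtOAc, rt
Reagents that add atoms: none
Why: catalytic hydrogenation of the cinnamate C=C and hydrogenolysis of the benzyl ester in one operation, which should leave the tert-butyl ester and the aryl ethers untouched and so differentiate the two carboxyl groups.

**Step 4**
Reactants: 8 2-methoxyresorcinol (2-methoxybenzene-1,3-diol)
Product: 10 2,4-dihydroxy-3-methoxybenzaldehyde, via iminium chloride 9 (not isolated)
Conditions: POCl3, DMF, MeCN, 0 °C to rt; then H2O, 50 °C
Reagents that add atoms: N,N-dimethylformamide, CN(C)C=O; water, O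
Why: Vilsmeier–Haack formylation of a resorcinol, which should occur at C4 (ortho to one hydroxyl, para to the other; C4 and C6 are equivalent) and stop after one formylation because iminium salt 9 is deactivated.

**Step 5**
Reactants: 10 2,4-dihydroxy-3-methoxybenzaldehyde
Product: 11 5-bromo-2,4-dihydroxy-3-methoxybenzaldehyde
Conditions: Br2 (1.0 equiv), AcOH, rt
Reagents that add atoms: bromine, BrBr
Why: electrophilic aromatic bromination, directed to C5 because it is ortho to the 4-OH and para to the 2-OH whereas C6 is meta to both.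

**Step 6**
Reactants: 11 5-bromo-2,4-dihydroxy-3-methoxybenzaldehyde
Product: 12 2,4-dihydroxy-3,5-dimethoxybenzaldehyde
Conditions: NaOMe (excess), CuBr (cat.), DMF–MeOH, 110 °C; then aq. HCl
Reagents that add atoms: sodium methoxide, [Na+].[O-]C
Why: Ullmann-type copper-catalysed methoxylation of a bromide ortho to a phenoxide (the reaction type that converts 5-bromovanillin into syringaldehyde), with the phenoxides protecting the aldehyde against Cannizzaro reaction.

**Step 7**
Reactants: 7 2-[4-(3-tert-butoxy-3-oxopropyl)-2,6-dimethoxyphenoxy]acetic acid; 12 2,4-dihydroxy-3,5-dimethoxybenzaldehyde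
Product: 14 tert-butyl 3-{4-[(7-acetoxy-6,8-dimethoxy-2-oxo-2H-chromen-3-yl)oxy]-3,5-dimethoxyphenyl}propanoate, via aryl ester 13 (not isolated)
Conditions: Ac2O, Et3N, 110 °C
Reagents that add atoms: acetic anhydride, CC(=O)OC(C)=O
Why: Perkin–Oglialoro coumarin synthesis, in which both phenols are acylated, the aryloxyacetyl group ends on O2 as in ester 13, and its α-CH2 (acidified by the aryloxy group) condenses intramolecularly with the formyl group and dehydrates to the 3-aryloxycoumarin, leaving O7 as the acetate needed later.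

**Step 8**
Reactants: 14 tert-butyl 3-{4-[(7-acetoxy-6,8-dimethoxy-2-oxo-2H-chromen-3-yl)oxy]-3,5-dimethoxyphenyl}propanoate
Product: 15 3-{4-[(7-acetoxy-6,8-dimethoxy-2-oxo-2H-chromen-3-yl)oxy]-3,5-dimethoxyphenyl}propanoic acid
Conditions: TFA, CH2Cl2, 0 °C to rt
Reagents that add atoms: none
Why: acidolysis of a tert-butyl ester (alkyl–oxygen cleavage with loss of isobutene) under anhydrous conditions, which should spare the aryl acetate, the lactone and the enol-ether linkage that a saponification would attack.

**Step 9**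
Reactants: 15 3-{4-[(7-acetoxy-6,8-dimethoxy-2-oxo-2H-chromen-3-yl)oxy]-3,5-dimethoxyphenyl}propanoic acid
Product: 16 7-acetoxy-3-[(4,6-dimethoxy-3-oxo-2,3-dihydro-1H-inden-5-yl)oxy]-6,8-dimethoxy-2H-chromen-2-one
Conditions: Eaton's reagent (P2O5 in MsOH), rt
Reagents that add atoms: none
Why: intramolecular Friedel–Crafts acylation at a position ortho to one methoxy and para to the other; the two free positions of the symmetric ring are equivalent, so a single indanone should form, and the acetylated coumarin ring is too electron-poor to compete.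

**Step 10**
Reactants: 16 7-acetoxy-3-[(4,6-dimethoxy-3-oxo-2,3-dihydro-1H-inden-5-yl)oxy]-6,8-dimethoxy-2H-chromen-2-one
Product: 18 7-acetoxy-3-[(6,8-dimethoxy-2-oxo-3,4-dihydro-2H-chromen-7-yl)oxy]-6,8-dimethoxy-2H-chromen-2-one, via Criegee adduct 17 (not isolated)
Conditions: mCPBA (1.5 equiv), TFA (cat.), CH2Cl2, 0 °C to rt, dark
Reagents that add atoms: meta-chloroperoxybenzoic acid, OOC(=O)c1cccc(Cl)c1
Why: Baeyer–Villiger oxidation: acid-catalysed addition of the peracid to the indanone carbonyl gives Criegee adduct 17, and the aryl carbon (future C8a'), anti-periplanar to the O–O bond, shifts from carbon to oxygen with loss of 3-chlorobenzoate, creating the C8a'–O1' and O1'–C2' bonds. The closest known reaction type is the peracid oxidation of methoxy-substituted 1-indanones to 3,4-dihydrocoumarins. Ring B is not closed end to end but arises by expansion of the five-membered ketone to the six-membered aryl lactone through this 1,2-shift, and no stereocentre is formed (that of 17 is lost on migration). The step needs aryl rather than CH2 migration, and oxidation of the ketone in preference to the rest of the molecule. The first should be secured by the methoxy groups ortho (C8') and para (C6') to the migrating carbon, which stabilise the developing positive charge far better than the primary CH2 can; the second by the acetylated, lactone-conjugated ring A and its electron-poor C3=C4 bond, which should be inert to the peracid at this temperature.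

**Step 11**
Reactants: 18 7-acetoxy-3-[(6,8-dimethoxy-2-oxo-3,4-dihydro-2H-chromen-7-yl)oxy]-6,8-dimethoxy-2H-chromen-2-one
Product: 19 7-acetoxy-3-[(6,8-dimethoxy-2-oxo-2H-chromen-7-yl)oxy]-6,8-dimethoxy-2H-chromen-2-one
Conditions: DDQ, 1,4-dioxane, reflux
Reagents that add atoms: none
Why: DDQ dehydrogenation of a 3,4-dihydrocoumarin by hydride abstraction from benzylic C4' (assisted by O1' ortho and the C7' aryloxy oxygen para to C4a') and loss of H3'; it is run before deacetylation because the aryl lactone of 18 would be opened by methanol and a free phenol would be oxidised by the quinone.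

**Step 12**
Reactants: 19 7-acetoxy-3-[(6,8-dimethoxy-2-oxo-2H-chromen-7-yl)oxy]-6,8-dimethoxy-2H-chromen-2-one
Product: 20 7-hydroxy-3-[(6,8-dimethoxy-2-oxo-2H-chromen-7-yl)oxy]-6,8-dimethoxy-2H-chromen-2-one (CNP0278842.0)
Conditions: K2CO3 (cat.), MeOH/CH2Cl2, 0 °C; then dil. HCl
Reagents that add atoms: none
Why: base-catalysed transesterification (Zemplén-type methanolysis) should remove the phenyl acetate much faster than either coumarin lactone is attacked, and any ring-opened coumarinate should reclose on the acidic work-up.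

**Compound list**
1 | syringaldehyde (4-hydroxy-3,5-dimethoxybenzaldehyde) | COc1cc(C=O)cc(OC)c1O | starting material
2 | benzyl bromoacetate | BrCC(=O)OCc1ccccc1 | starting material
3 | benzyl 2-(4-formyl-2,6-dimethoxyphenoxy)acetate | COc1cc(C=O)cc(OC)c1OCC(=O)OCc1ccccc1 | intermediate
4 | tert-butyl (triphenylphosphoranylidene)acetate | CC(C)(C)OC(=O)C=P(c1ccccc1)(c1ccccc1)c1ccccc1 | starting material
5 | tert-butyl (E)-3-[4-(2-benzyloxy-2-oxoethoxy)-3,5-dimethoxyphenyl]prop-2-enoate | COc1cc(/C=C/C(=O)OC(C)(C)C)cc(OC)c1OCC(=O)OCc1ccccc1 | intermediate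
6 | benzyl 2-[4-(3-tert-butoxy-3-oxopropyl)-2,6-dimethoxyphenoxy]acetate | COc1cc(CCC(=O)OC(C)(C)C)cc(OC)c1OCC(=O)OCc1ccccc1 | intermediate
7 | 2-[4-(3-tert-butoxy-3-oxopropyl)-2,6-dimethoxyphenoxy]acetic acid | COc1cc(CCC(=O)OC(C)(C)C)cc(OC)c1OCC(=O)O | intermediate
8 | 2-methoxyresorcinol (2-methoxybenzene-1,3-diol) | COc1c(O)cccc1O | starting material
9 | (2,4-dihydroxy-3-methoxybenzylidene)dimethyliminium chloride | C[N+](C)=Cc1ccc(O)c(OC)c1O.[Cl-] | intermediate
10 | 2,4-dihydroxy-3-methoxybenzaldehyde | COc1c(O)ccc(C=O)c1O | intermediate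
11 | 5-bromo-2,4-dihydroxy-3-methoxybenzaldehyde | COc1c(O)c(Br)cc(C=O)c1O | intermediate
12 | 2,4-dihydroxy-3,5-dimethoxybenzaldehyde | COc1cc(C=O)c(O)c(OC)c1O | intermediate
13 | 3-acetoxy-6-formyl-2,4-dimethoxyphenyl 2-[4-(3-tert-butoxy-3-oxopropyl)-2,6-dimethoxyphenoxy]acetate | COc1cc(C=O)c(OC(=O)COc2c(OC)cc(CCC(=O)OC(C)(C)C)cc2OC)c(OC)c1OC(C)=O | intermediate
14 | tert-butyl 3-{4-[(7-acetoxy-6,8-dimethoxy-2-oxo-2H-chromen-3-yl)oxy]-3,5-dimethoxyphenyl}propanoate | COc1cc(CCC(=O)OC(C)(C)C)cc(OC)c1Oc1cc2cc(OC)c(OC(C)=O)c(OC)c2oc1=O | intermediate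
15 | 3-{4-[(7-acetoxy-6,8-dimethoxy-2-oxo-2H-chromen-3-yl)oxy]-3,5-dimethoxyphenyl}propanoic acid | COc1cc(CCC(=O)O)cc(OC)c1Oc1cc2cc(OC)c(OC(C)=O)c(OC)c2oc1=O | intermediate
16 | 7-acetoxy-3-[(4,6-dimethoxy-3-oxo-2,3-dihydro-1H-inden-5-yl)oxy]-6,8-dimethoxy-2H-chromen-2-one | O=C1CCc2cc(OC)c(Oc3cc4cc(OC)c(OC(C)=O)c(OC)c4oc3=O)c(OC)c12 | intermediate
17 | Criegee adduct: 6-[(7-acetoxy-6,8-dimethoxy-2-oxo-2H-chromen-3-yl)oxy]-1-hydroxy-5,7-dimethoxy-2,3-dihydro-1H-inden-1-yl 3-chloroperoxybenzoate (racemic, transient) | OC1(OOC(=O)c2cccc(Cl)c2)CCc2cc(OC)c(Oc3cc4cc(OC)c(OC(C)=O)c(OC)c4oc3=O)c(OC)c12 | intermediate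
18 | 7-acetoxy-3-[(6,8-dimethoxy-2-oxo-3,4-dihydro-2H-chromen-7-yl)oxy]-6,8-dimethoxy-2H-chromen-2-one | O=C1CCc2cc(OC)c(Oc3cc4cc(OC)c(OC(C)=O)c(OC)c4oc3=O)c(OC)c2O1 | intermediate
19 | 7-acetoxy-3-[(6,8-dimethoxy-2-oxo-2H-chromen-7-yl)oxy]-6,8-dimethoxy-2H-chromen-2-one | COc1cc2cc(Oc3c(OC)cc4ccc(=O)oc4c3OC)c(=O)oc2c(OC)c1OC(C)=O | intermediate
20 | 7-hydroxy-3-[(6,8-dimethoxy-2-oxo-2H-chromen-7-yl)oxy]-6,8-dimethoxy-2H-chromen-2-one (CNP0278842.0) | COc1cc2cc(Oc3c(OC)cc4ccc(=O)oc4c3OC)c(=O)oc2c(OC)c1O | target

**Step count**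
Total: 12 steps. Longest linear sequence: 9 steps (steps 1–3, then 7–12; the branch through steps 4–6 and 7–12 is equally long).

**Steps most likely to fail**

Step 10 (key step). Peracid addition to the hindered, donor-deactivated carbonyl may be slow, so that oxidation of the electron-rich ring or migration of the CH2 group competes. The same aryl-to-oxygen shift can then be run on an aldehyde, where it is more dependable. Setting out from 14, Vilsmeier–Haack formylation (POCl3, DMF, 60 °C) at the ring-B position ortho to one methoxy group and para to the other would give, through the iminium chloride F1 that is hydrolysed on work-up, tert-butyl 3-{4-[(7-acetoxy-6,8-dimethoxy-2-oxo-2H-chromen-3-yl)oxy]-2-formyl-3,5-dimethoxyphenyl}propanoate F2. A Dakin-type Baeyer–Villiger oxidation with mCPBA in CH2Cl2 would convert it into the aryl formate F3. TFA in wet CH2Cl2 would then cleave the formate and the tert-butyl ester to the hydroxy acid F4, which should lactonise on warming with catalytic TsOH in toluene and rejoin the route at 18.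

Step 11. Hydride abstraction from C4' is not assisted by a methoxy group ortho or para to C4a', so the dehydrogenation may stall or give decomposition on prolonged heating with the quinone. The double bond can instead be introduced by substitution and elimination. Setting out from 18, Wohl–Ziegler bromination (NBS, AIBN, PhCF3, reflux) at benzylic C4' would give racemic 7-acetoxy-3-[(4-bromo-6,8-dimethoxy-2-oxo-3,4-dihydro-2H-chromen-7-yl)oxy]-6,8-dimethoxy-2H-chromen-2-one F5. Treatment with Et3N in CH2Cl2 at rt should then eliminate HBr through the lactone enolate and return to the route at 19.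

Step 7. At 110 °C, condensation of the aldehyde with acetic anhydride itself (leading to the 3-unsubstituted coumarin) and thermal loss of the tert-butyl ester may erode the desired pathway. The two bonds can be formed separately under mild conditions. Setting out from 12, acetylation with one equivalent of Ac2O and pyridine in CH2Cl2 at 0 °C should take place at the 4-OH (the 2-OH being chelated to the formyl group) and give 4-formyl-3-hydroxy-2,6-dimethoxyphenyl acetate F6. Carbodiimide esterification with acid 7 (EDC·HCl, DMAP, CH2Cl2) would give 13, now isolated. An intramolecular Knoevenagel condensation with Et3N or DBU in MeCN at rt should then close ring A and return to the route at 14.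

**Further compounds**
F1 | step 10 | {6-[(7-acetoxy-6,8-dimethoxy-2-oxo-2H-chromen-3-yl)oxy]-2-(3-tert-butoxy-3-oxopropyl)-3,5... ring-B benzylidene}dimethyliminium chloride (Vilsmeier iminium salt of 14, formylated ortho to the side chain) | C[N+](C)=Cc1c(CCC(=O)OC(C)(C)C)cc(OC)c(Oc2cc3cc(OC)c(OC(C)=O)c(OC)c3oc2=O)c1OC.[Cl-]
F2 | step 10 | tert-butyl 3-{4-[(7-acetoxy-6,8-dimethoxy-2-oxo-2H-chromen-3-yl)oxy]-2-formyl-3,5-dimethoxyphenyl}propanoate | O=Cc1c(CCC(=O)OC(C)(C)C)cc(OC)c(Oc2cc3cc(OC)c(OC(C)=O)c(OC)c3oc2=O)c1OC
F3 | step 10 | tert-butyl 3-{4-[(7-acetoxy-6,8-dimethoxy-2-oxo-2H-chromen-3-yl)oxy]-2-(formyloxy)-3,5-dimethoxyphenyl}propanoate | O=COc1c(CCC(=O)OC(C)(C)C)cc(OC)c(Oc2cc3cc(OC)c(OC(C)=O)c(OC)c3oc2=O)c1OC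
F4 | step 10 | 3-{4-[(7-acetoxy-6,8-dimethoxy-2-oxo-2H-chromen-3-yl)oxy]-2-hydroxy-3,5-dimethoxyphenyl}propanoic acid | Oc1c(CCC(=O)O)cc(OC)c(Oc2cc3cc(OC)c(OC(C)=O)c(OC)c3oc2=O)c1OC
F5 | step 11 | 7-acetoxy-3-[(4-bromo-6,8-dimethoxy-2-oxo-3,4-dihydro-2H-chromen-7-yl)oxy]-6,8-dimethoxy-2H-chromen-2-one (racemic) | O=C1CC(Br)c2cc(OC)c(Oc3cc4cc(OC)c(OC(C)=O)c(OC)c4oc3=O)c(OC)c2O1
F6 | step 7 | 4-formyl-3-hydroxy-2,6-dimethoxyphenyl acetate | COc1cc(C=O)c(O)c(OC)c1OC(C)=O
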